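A percentage point of the electrophile charged is a small unit: in beta, the flask asked about, the last reading, 3.8 % at 5.00 h, stands for 30.4 mM of product. By the steps on offer, product forms as electrophile, the limiting reagent, meets dissolved nucleophile, while solid nucleophile dissolves and gas enters as free base.

- beta: electrophile 0.80 M; solid nucleophile 0.96 M; gas 39 mM (held); the very flask that is asked about, followed so far
- flask: electrophile 0.80 M; solid nucleophile 0.960 M; gas 39 mM (held); time 10 h

- beta (time / h: product / %, electrophile / %): 0.417: 0.4, 100.1; 0.667: 0.7, 99.4; 1.00: 0.6, 100.0; 2.00: 1.2, 99.2; 3.00: 1.3, 97.8; 5.00: 3.8, 95.7

(standard deviation of a reading: 0.3 percentage points)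

- for acid set free the idle adduct is counted in
- as a solid, counted per litre of solution: solid nucleophile
- at the start none of free base is dissolved
- what was read earlier has a scatter of 0.3 percentage points, one standard deviation
- what may be going on: acid set free + free base <-> idle adduct; solid nucleophile <-> nucleophile; acid set free + free base <-> salt of the base; gas <-> free base; electrophile + nucleophile -> acid set free + product; nucleophile + acid set free <-> protonated nucleophile
- at the start none of the solid nucleophile is in solution

- ochre: doubling the solubility of the solid nucleophile, all else as stated
- violet: doubling the dissolution coefficient of the solid nucleophile, all else as stated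
- amber: doubling the saturation concentration of gas, all else as stated
- grey: doubling the transfer coefficient of the gas, all else as stated

- product at 10 h, in percent of the electrophile charged
- the change that raises the amount of product at 10 h, in percent of the electrophile charged most ("none" if none brings more than 2 percentage points) (ochre / violet / amber / grey / none)
- amount of product at 10 h, in percent of the electrophile charged, after amber

Two chemists read these points differently. The first, who made the forecast, reads a straight line of about 0.67 %/h with no visible lag, and grants the later points a hint of acceleration. That line, drawn to 6.7 % at 10 h, puts 3.35 % at 5.00 h, and the reading there is 3.8 %, a gap of 0.45 percentage points against a scatter of 0.3 points.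

The second takes the gap seriously and lets the readings set the curve. Taken as a power of time, the readings at 2.00 h and 5.00 h give the exponent n = 1.26. This n is the growth exponent, the power of time linking two readings, and it carries their scatter. My own reckoning sides with the second chemist: the last reading, carried to 10 h with n, gives 9.09 %.

The forecast says 6.7 %, less than my 9.09 %, names ochre as the best change, and gives 7 % after amber, on the ground that “Dissolution is therefore quick compared with reaction”.

The simulation gives 11.5 % at 10 h and 11.7 % after amber. Ochre gains 9.8 points, against 5.1 points for violet and 0.21 points for amber. The forecast stands within its margins on all three answers.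

    acid set free + free base ⇌ idle adduct, settled at all times (K = 19.0 M⁻¹)
    solid nucleophile ⇌ nucleophile, rate k2*(cs2 - [nucleophile]) while solid is left; crystals form when [nucleophile] > cs2 (solubility = 0.220 M, k = 0.160 h⁻¹)
    acid set free + free base ⇌ salt of the base, settled at all times (K = 72000 M⁻¹)
    gas ⇌ free base, rate k4*(csat - [free base]) (kL = 1.00 h⁻¹)
    electrophile + nucleophile → acid set free + product (k = 0.150 M⁻¹ h⁻¹)
    nucleophile + acid set free ⇌ protonated nucleophile, settled at all times (K = 3700 M⁻¹)

My 9.09 % lies nearer 11.5 % than the forecast's 6.7 %. Carried from the 4.20 % standing at 5.00 h, n gives 10.1 % at 10 h, still below 11.5 %. On the neighbouring flask, left until 4.0 h, the straight line has its region and gives 2.68 %, n carried back from the last reading gives 2.87 %, and that flask holds 2.93 %.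

All runs are calculated on assumed constants; the scatter is artificial.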